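The C30 apocarotenoid is cut at the C10–C11 single bond of the conjugated octaene chain (carotenoid numbering), the sp2–sp2 link between the C9=C10 and C11=C12 double bonds. A final, protecting-group-free Suzuki–Miyaura alkenyl–alkenyl coupling joins a C14 (E,E)-dienyl iodide carrying the (3R,6R)-3-hydroxy-ε ring (the 4-hydroxy-2,6,6-trimethylcyclohex-2-enyl ring) to an all-E C16 hexaenyl pinacol boronate ending in the free allylic alcohol, and delivers the target directly. The step exploits that C10 and C11 are both CH termini of E-alkenes, so geometry set separately in each half (syn-carboalumination; Takai–Utimoto olefination) is transferred with retention while the ring stereocentres C3 and C6 stay untouched.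

Key step: step 8

Remark on numbering: carotenoid numbering is used throughout (ring C1–C6, chain C7–C15, then C15'–C8' towards the hydroxymethyl end).
Assumption: enantiopure (R)-α-ionone, the C10 dialdehyde 9 and the C5 phosphonate 10 are taken as purchasable materials.
Remark on handling: all polyenes are kept under argon and in dim light.

Step 1
Reactants: 1 (R)-α-ionone
Product: 2 (3R,6R)-3-hydroxy-α-ionone
Conditions: cytochrome P450 monooxygenase (P450-BM3 variant selected for trans-3-hydroxylation of α-ionone, E. coli lysate), NADP+ (cat.), glucose/glucose dehydrogenase, air, KPi pH 7.5, 2% DMSO, 25 °C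
Reagents that add atoms: dioxygen, O=O
Why: Enzymatic allylic C–H hydroxylation (P450 hydrogen abstraction/oxygen rebound), a reaction type established for α-ionone, should attack the ring allylic CH2 (C3) and deliver oxygen to the ring face anti to the C6 side chain, so that the fixed 6R centre and the enzyme pocket together set C3 as R (3,6-trans) while the enone and C6 remain untouched.

Step 2
Reactants: 2 (3R,6R)-3-hydroxy-α-ionone
Product: 3 (3R,6R)-3-(trimethylsilyloxy)-α-ionone
Conditions: TMSCl, imidazole, CH2Cl2, 0 °C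
Reagents that add atoms: chlorotrimethylsilane, C[Si](C)(C)Cl
Why: Standard O-silylation of the secondary allylic alcohol; the TMS ether only has to mask the hydroxyl during the strongly basic step 3 and is shed in the work-up of step 4, so no separate deprotection step is spent.

Step 3
Reactants: 3 (3R,6R)-3-(trimethylsilyloxy)-α-ionone
Product: 5 {[(1R,4R)-4-[(1E)-but-1-en-3-yn-1-yl]-3,5,5-trimethylcyclohex-2-en-1-yl]oxy}trimethylsilane, via enol phosphate 4 (not isolated)
Conditions: LDA (1.05 equiv), THF, −78 °C; ClP(O)(OEt)2, −78 °C → rt; then LDA (2.3 equiv), THF, −78 °C → rt; H2O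
Reagents that add atoms: diethyl chlorophosphate, CCOP(=O)(Cl)OCC (its atoms stay only in intermediate 4)
Why: Methyl ketone to terminal alkyne via the enol phosphate (kinetic LDA deprotonation at the methyl group, O-phosphorylation, then LDA-induced elimination), a sequence established for β-ionone; deprotonation at the hindered doubly allylic C6–H is kinetically disfavoured at low temperature, so the 6R centre should survive, and the TMS ether is inert to amide base.

Step 4
Reactants: 5 {[(1R,4R)-4-[(1E)-but-1-en-3-yn-1-yl]-3,5,5-trimethylcyclohex-2-en-1-yl]oxy}trimethylsilane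
Product: 8 (1R,4R)-4-[(1E,3E)-4-iodo-3-methylbuta-1,3-dien-1-yl]-3,5,5-trimethylcyclohex-2-en-1-ol, via alkenylalane 6 (not isolated), via TMS-protected dienyl iodide 7 (not isolated)
Conditions: Me3Al (2.5 equiv), Cp2ZrCl2 (0.3 equiv), CH2Cl2, 0 °C → rt; I2, THF, −30 → 0 °C; aq. work-up, then K2CO3, MeOH, rt
Reagents that add atoms: trimethylaluminium, C[Al](C)C; iodine, II
Why: Zr-catalysed syn-carboalumination of the terminal alkyne (Negishi carboalumination; methyl to the internal carbon, aluminium to the terminus) fixes the E geometry of the trisubstituted C9=C10 bond, iodinolysis of the C–Al bond proceeds with retention, and carbonate-catalysed methanolysis removes the TMS group without acid, to which the allylic C3 carbinol would be sensitive.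

Step 5
Reactants: 9 (2E,4E,6E)-2,7-dimethylocta-2,4,6-trienedial (2.5 equiv), 10 ethyl (2E)-4-(diethoxyphosphoryl)-2-methylbut-2-enoate
Product: 11 ethyl (2E,4E,6E,8E,10E)-2,6,11-trimethyl-12-oxododeca-2,4,6,8,10-pentaenoate
Conditions: 10, LiHMDS, THF, −78 °C; added slowly to 9, THF, −78 → 0 °C
Reagents that add atoms: none
Why: Vinylogous Horner–Wadsworth–Emmons olefination through the α-carbon of the phosphonate anion should give the new C11'=C12' bond with the usual E preference and carry over the E-trisubstituted ester alkene; inverse addition to an excess of the symmetrical dialdehyde should hold the reaction at mono-olefination, and unreacted 9 is recovered.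

Step 6
Reactants: 11 ethyl (2E,4E,6E,8E,10E)-2,6,11-trimethyl-12-oxododeca-2,4,6,8,10-pentaenoate
Product: 12 ethyl (2E,4E,6E,8E,10E,12E)-2,6,11-trimethyl-13-(4,4,5,5-tetramethyl-1,3,2-dioxaborolan-2-yl)trideca-2,4,6,8,10,12-hexaenoate
Conditions: CrCl2 (8 equiv), Cl2CHBpin (2 equiv), LiI (4 equiv), THF, rt, dark
Reagents that add atoms: 2-(dichloromethyl)-4,4,5,5-tetramethyl-1,3,2-dioxaborolane, ClC(Cl)B1OC(C)(C)C(C)(C)O1
Why: Takai–Utimoto boryl-olefination: the geminal dichromium carbenoid formed from the dihalomethylboronate adds to the aldehyde and anti-periplanar elimination should give the E-alkenyl boronate (C11=C12) selectively, Cr(II) leaving the conjugated ester and the polyene untouched.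

Step 7
Reactants: 12 ethyl (2E,4E,6E,8E,10E,12E)-2,6,11-trimethyl-13-(4,4,5,5-tetramethyl-1,3,2-dioxaborolan-2-yl)trideca-2,4,6,8,10,12-hexaenoate
Product: 13 (2E,4E,6E,8E,10E,12E)-2,6,11-trimethyl-13-(4,4,5,5-tetramethyl-1,3,2-dioxaborolan-2-yl)trideca-2,4,6,8,10,12-hexaen-1-ol
Conditions: DIBAL-H (2.3 equiv), CH2Cl2, −78 °C; Rochelle salt
Reagents that add atoms: none
Why: DIBAL-H reduces the conjugated ester by 1,2-hydride delivery to the primary allylic alcohol at −78 °C, conditions under which alkenyl pinacol boronates (as in the reduction of β-boryl acrylates) and the polyene should persist, and the neutral tartrate work-up avoids boronate hydrolysis.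

Step 8
Reactants: 8 (1R,4R)-4-[(1E,3E)-4-iodo-3-methylbuta-1,3-dien-1-yl]-3,5,5-trimethylcyclohex-2-en-1-ol, 13 (2E,4E,6E,8E,10E,12E)-2,6,11-trimethyl-13-(4,4,5,5-tetramethyl-1,3,2-dioxaborolan-2-yl)trideca-2,4,6,8,10,12-hexaen-1-ol
Product: 14 (3R,6R)-3-hydroxy-8'-apo-ε-caroten-8'-ol (target)
Conditions: Pd(OAc)2 (5 mol %), SPhos (10 mol %), K3PO4 (3 M aq., 3 equiv), THF, degassed, 30 °C, dark
Reagents that add atoms: none
Why: Pd(0)–SPhos inserts into the C10–I bond of 8 with retention, the hexaenyl group of 13 is transferred from the base-activated boronate to palladium with retention, and reductive elimination forms the C10–C11 σ-bond. The closest known reaction type is the Suzuki–Miyaura alkenyl iodide/alkenyl boronate coupling used to assemble retinoid and carotenoid polyenes. No ring is closed and no new stereocentre is created; C3 and C6 come unchanged from 8. The step needs stereoretention at C9=C10 and C11=C12 and chemoselectivity beside two free hydroxyls. The substrates secure this because both E geometries are already fixed in isolable partners, the only C–I bond sits at C10, and the alcohols are inert to palladium and phosphate. Mild aqueous phosphate at 30 °C with exclusion of light and oxygen should suppress protodeboronation, homocoupling and E/Z isomerisation of the octaene.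

Compound list
1 | (R)-α-ionone, (3E)-4-[(1R)-2,6,6-trimethylcyclohex-2-en-1-yl]but-3-en-2-one | CC1=CCCC(C)(C)[C@H]1/C=C/C(C)=O | starting material
2 | (3R,6R)-3-hydroxy-α-ionone, (3E)-4-[(1R,4R)-4-hydroxy-2,6,6-trimethylcyclohex-2-en-1-yl]but-3-en-2-one | CC1=C[C@H](O)CC(C)(C)[C@H]1/C=C/C(C)=O | intermediate
3 | (3R,6R)-3-(trimethylsilyloxy)-α-ionone, (3E)-4-[(1R,4R)-2,6,6-trimethyl-4-(trimethylsilyloxy)cyclohex-2-en-1-yl]but-3-en-2-one | CC1=C[C@H](O[Si](C)(C)C)CC(C)(C)[C@H]1/C=C/C(C)=O | intermediate
4 | enol phosphate, diethyl (3E)-4-[(1R,4R)-2,6,6-trimethyl-4-(trimethylsilyloxy)cyclohex-2-en-1-yl]buta-1,3-dien-2-yl phosphate | CC1=C[C@H](O[Si](C)(C)C)CC(C)(C)[C@H]1/C=C/C(=C)OP(=O)(OCC)OCC | intermediate (not isolated)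
5 | {[(1R,4R)-4-[(1E)-but-1-en-3-yn-1-yl]-3,5,5-trimethylcyclohex-2-en-1-yl]oxy}trimethylsilane | CC1=C[C@H](O[Si](C)(C)C)CC(C)(C)[C@H]1/C=C/C#C | intermediate
6 | alkenylalane, dimethyl{(1E,3E)-2-methyl-4-[(1R,4R)-2,6,6-trimethyl-4-(trimethylsilyloxy)cyclohex-2-en-1-yl]buta-1,3-dien-1-yl}alumane | CC1=C[C@H](O[Si](C)(C)C)CC(C)(C)[C@H]1/C=C/C(C)=C/[Al](C)C | intermediate (not isolated)
7 | TMS-protected dienyl iodide, {[(1R,4R)-4-[(1E,3E)-4-iodo-3-methylbuta-1,3-dien-1-yl]-3,5,5-trimethylcyclohex-2-en-1-yl]oxy}trimethylsilane | CC1=C[C@H](O[Si](C)(C)C)CC(C)(C)[C@H]1/C=C/C(C)=C/I | intermediate (not isolated)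
8 | (1R,4R)-4-[(1E,3E)-4-iodo-3-methylbuta-1,3-dien-1-yl]-3,5,5-trimethylcyclohex-2-en-1-ol | CC1=C[C@H](O)CC(C)(C)[C@H]1/C=C/C(C)=C/I | intermediate
9 | (2E,4E,6E)-2,7-dimethylocta-2,4,6-trienedial (C10 dialdehyde) | O=C/C(C)=C/C=C/C=C(C)/C=O | starting material
10 | ethyl (2E)-4-(diethoxyphosphoryl)-2-methylbut-2-enoate (C5 phosphonate) | CCOC(=O)/C(C)=C/CP(=O)(OCC)OCC | starting material
11 | ethyl (2E,4E,6E,8E,10E)-2,6,11-trimethyl-12-oxododeca-2,4,6,8,10-pentaenoate | CCOC(=O)/C(C)=C/C=C/C(C)=C/C=C/C=C(C)/C=O | intermediate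
12 | ethyl (2E,4E,6E,8E,10E,12E)-2,6,11-trimethyl-13-(4,4,5,5-tetramethyl-1,3,2-dioxaborolan-2-yl)trideca-2,4,6,8,10,12-hexaenoate | CCOC(=O)/C(C)=C/C=C/C(C)=C/C=C/C=C(C)/C=C/B1OC(C)(C)C(C)(C)O1 | intermediate
13 | (2E,4E,6E,8E,10E,12E)-2,6,11-trimethyl-13-(4,4,5,5-tetramethyl-1,3,2-dioxaborolan-2-yl)trideca-2,4,6,8,10,12-hexaen-1-ol | OC/C(C)=C/C=C/C(C)=C/C=C/C=C(C)/C=C/B1OC(C)(C)C(C)(C)O1 | intermediate
14 | (3R,6R)-3-hydroxy-8'-apo-ε-caroten-8'-ol, (2E,4E,6E,8E,10E,12E,14E,16E)-17-[(1R,4R)-4-hydroxy-2,6,6-trimethylcyclohex-2-en-1-yl]-2,6,11,15-tetramethylheptadeca-2,4,6,8,10,12,14,16-octaen-1-ol | CC1=C[C@H](O)CC(C)(C)[C@H]1/C=C/C(C)=C/C=C/C(C)=C/C=C/C=C(C)/C=C/C=C(\C)CO | target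

Total step count: 8. Longest linear sequence: 5 steps (steps 1, 2, 3, 4, 8); the C16 branch (steps 5, 6, 7) joins at step 8.

Steps most likely to fail

Step 1. What may go wrong: low conversion in the enzymatic C–H hydroxylation, attack at the wrong position or ring face, or over-oxidation of the new carbinol to the 3-ketone. The fallback sets out from 1 and comes back to the route at 2, using only small-molecule chemistry. Ketalisation of 1 (ethylene glycol, triethyl orthoformate, cat. p-TsOH) should give the dioxolane ketal of (R)-α-ionone F1. Allylic oxidation of the ring CH2 (t-BuOOH, cat. Rh2(cap)4) should give the 3-oxo ketal F2. Luche reduction (NaBH4, CeCl3, MeOH, −40 °C), with hydride expected to add anti to the C6 side chain, should give mainly the cis (3S,6R) hydroxy ketal F3. Mitsunobu inversion (4-nitrobenzoic acid, PPh3, DIAD, THF, 0 °C) should give the trans (3R,6R) 4-nitrobenzoate ketal F4. Methanolysis (K2CO3, MeOH) should give the trans (3R,6R) hydroxy ketal F5, and PPTS in acetone–water should unmask the methyl ketone to give 2.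

Step 3. What may go wrong: excess LDA may remove the doubly allylic C6–H of 4 or 5, leading to epimerisation at C6, double-bond migration into conjugation, or 1,4-elimination of silanolate. The fallback sets out from 3 and comes back to the route at 8; it avoids the alkyne and the second strong-base stage. Boron-Wittig olefination of ketone 3 with lithiated bis[(pinacolato)boryl]methane (CH2(Bpin)2, LiTMP, THF, −78 °C → rt) should give the (1E,3E)-dienyl pinacol boronate F6, with the boryl group placed trans to the larger alkenyl substituent and any Z isomer removed by chromatography. Iododeboronation with retention (aq. NaOH, I2, THF, 0 °C) should give 7, and K2CO3/MeOH as in step 4 should give 8.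

Step 8. What may go wrong: protodeboronation of the hexaenyl boronate under aqueous base, oxidative homocoupling, or base- and palladium-induced E/Z isomerisation of the octaene. The fallback sets out from 11 (with 8 as partner) and comes back to the route at 14; it replaces the base-mediated boron coupling with a neutral Stille coupling. Chromium(II)-mediated stannyl-olefination of 11 (Bu3SnCHBr2, CrCl2, LiI, THF/DMF, rt) should give the (E)-stannyl hexaenoate F7. DIBAL-H (CH2Cl2, −78 °C) should give the stannyl hexaenol F8. Stille coupling of F8 with 8 (Pd2(dba)3, AsPh3, NMP, rt, dark) should give 14.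

Further compounds
F1 | step 1 | 2-methyl-2-{(E)-2-[(1R)-2,6,6-trimethylcyclohex-2-en-1-yl]ethenyl}-1,3-dioxolane | CC1=CCCC(C)(C)[C@H]1/C=C/C1(C)OCCO1
F2 | step 1 | (4R)-3,5,5-trimethyl-4-[(E)-2-(2-methyl-1,3-dioxolan-2-yl)ethenyl]cyclohex-2-en-1-one | CC1=CC(=O)CC(C)(C)[C@H]1/C=C/C1(C)OCCO1
F3 | step 1 | (1S,4R)-3,5,5-trimethyl-4-[(E)-2-(2-methyl-1,3-dioxolan-2-yl)ethenyl]cyclohex-2-en-1-ol | CC1=C[C@@H](O)CC(C)(C)[C@H]1/C=C/C1(C)OCCO1
F4 | step 1 | (1R,4R)-3,5,5-trimethyl-4-[(E)-2-(2-methyl-1,3-dioxolan-2-yl)ethenyl]cyclohex-2-en-1-yl 4-nitrobenzoate | CC1=C[C@H](OC(=O)c2ccc(cc2)[N+](=O)[O-])CC(C)(C)[C@H]1/C=C/C1(C)OCCO1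
F5 | step 1 | (1R,4R)-3,5,5-trimethyl-4-[(E)-2-(2-methyl-1,3-dioxolan-2-yl)ethenyl]cyclohex-2-en-1-ol | CC1=C[C@H](O)CC(C)(C)[C@H]1/C=C/C1(C)OCCO1
F6 | step 3 | trimethyl({(1R,4R)-3,5,5-trimethyl-4-[(1E,3E)-3-methyl-4-(4,4,5,5-tetramethyl-1,3,2-dioxaborolan-2-yl)buta-1,3-dien-1-yl]cyclohex-2-en-1-yl}oxy)silane | CC1=C[C@H](O[Si](C)(C)C)CC(C)(C)[C@H]1/C=C/C(C)=C/B1OC(C)(C)C(C)(C)O1
F7 | step 8 | ethyl (2E,4E,6E,8E,10E,12E)-2,6,11-trimethyl-13-(tributylstannyl)trideca-2,4,6,8,10,12-hexaenoate | CCOC(=O)/C(C)=C/C=C/C(C)=C/C=C/C=C(C)/C=C/[Sn](CCCC)(CCCC)CCCC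
F8 | step 8 | (2E,4E,6E,8E,10E,12E)-2,6,11-trimethyl-13-(tributylstannyl)trideca-2,4,6,8,10,12-hexaen-1-ol | OC/C(C)=C/C=C/C(C)=C/C=C/C=C(C)/C=C/[Sn](CCCC)(CCCC)CCCC
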